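**Retrosynthetic overview**
- Feature: benzo ring A (C3a, C4, C5, C6, C7, C7a) shares the C3a–C7a bond with the dihydrofuran ring (O1, C2, C3, C3a, C7a). O1 can therefore carry C7a≡C7 as an ynol ether and C3 can carry C3a≡C4 as an alkyne, both held by the C2–C3 stereodyad.
- Key disconnection: (2+2+2) cyclotrimerisation of diyne 18 with alkyne 20 (which supplies C5–C6) forms C3a–C7a, C4–C5 and C6–C7. The dihydrofuran ring closes first in the metallacycle and ring A second, in the same operation.
- After it: the CH2O placeholder at C7 is oxidised to CHO, degraded to OH (Dakin-type), methylated, and both benzyl ethers are removed.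
- Before it: 18 comes from anti homopropargylic alcohol 10 by alkoxide/trichloroethylene ynol ether synthesis, hydroxymethylation of the lithium alkynyl ether and unmasking of the second alkyne.
- 10 comes from benzylated syringaldehyde 2 and chiral propargylic mesylate 8 (Marshall propargylation), which sets C2 and C3.

Key step: step 12

Remark on the chemistry: the alkyne that becomes C3a–C4 is kept as its triisopropylsilyl derivative until the ynol ether is complete, because n-BuLi would otherwise metalate both alkyne termini. For the same reason C7 is marked by a fluoride-stable CH2O group rather than a C-silyl group, and the C3 hydroxymethyl oxygen carries a benzyl group that cannot migrate to the neighbouring alkoxide.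

Step 1
Reactants: 1 syringaldehyde (4-hydroxy-3,5-dimethoxybenzaldehyde)
Product: 2 4-(benzyloxy)-3,5-dimethoxybenzaldehyde
Conditions: BnBr, K2CO3, DMF, rt
Reagents that add atoms: benzyl bromide, BrCc1ccccc1
Why: Williamson etherification of the phenoxide masks the phenol as a benzyl ether that should survive organozinc, KH and n-BuLi and leaves by hydrogenolysis at the end.

Step 2
Reactants: 3 (benzyloxy)acetaldehyde; 4 ethynyltri(propan-2-yl)silane
Product: 5 rac-1-(benzyloxy)-4-[tri(propan-2-yl)silyl]but-3-yn-2-ol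
Conditions: 4, n-BuLi, THF, −78 °C; then 3, −78 → 0 °C
Reagents that add atoms: none
Why: 1,2-addition of the lithium acetylide to the aldehyde gives the propargylic alcohol, whose stereocentre is erased in the next step.

Step 3
Reactants: 5 rac-1-(benzyloxy)-4-[tri(propan-2-yl)silyl]but-3-yn-2-ol
Product: 6 1-(benzyloxy)-4-[tri(propan-2-yl)silyl]but-3-yn-2-one
Conditions: MnO2 (excess), CH2Cl2, rt
Reagents that add atoms: none
Why: MnO2 oxidation of an activated (propargylic) alcohol gives the ynone under neutral conditions that leave the benzyl ether and the C–Si bond alone.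

Step 4
Reactants: 6 1-(benzyloxy)-4-[tri(propan-2-yl)silyl]but-3-yn-2-one
Product: 7 (2S)-1-(benzyloxy)-4-[tri(propan-2-yl)silyl]but-3-yn-2-ol
Conditions: RuCl[(R,R)-TsDPEN](p-cymene) (1 mol %), i-PrOH, rt
Reagents that add atoms: none
Why: Noyori asymmetric transfer hydrogenation of an alkynyl ketone, in which the alkyne is the π-directing group, so the (R,R) catalyst should deliver hydride to the face that gives the S carbinol (CH2OBn outranks the alkynyl carbon in the descriptor).

Step 5
Reactants: 7 (2S)-1-(benzyloxy)-4-[tri(propan-2-yl)silyl]but-3-yn-2-ol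
Product: 8 (2S)-1-(benzyloxy)-4-[tri(propan-2-yl)silyl]but-3-yn-2-yl methanesulfonate
Conditions: MsCl, Et3N, CH2Cl2, −78 °C
Reagents that add atoms: methanesulfonyl chloride, CS(=O)(=O)Cl
Why: O-sulfonylation with retention gives the propargylic mesylate needed for palladium-mediated umpolung.

Step 6
Reactants: 2 4-(benzyloxy)-3,5-dimethoxybenzaldehyde; 8 (2S)-1-(benzyloxy)-4-[tri(propan-2-yl)silyl]but-3-yn-2-yl methanesulfonate
Product: 10 (1S,2R)-2-[(benzyloxy)methyl]-1-[4-(benzyloxy)-3,5-dimethoxyphenyl]-4-[tri(propan-2-yl)silyl]but-3-yn-1-ol, via allenylzinc 9 (not isolated)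
Conditions: Pd(OAc)2 (5 mol %), PPh3 (5 mol %), Et2Zn (3 equiv), THF, −78 → −20 °C
Reagents that add atoms: none
Why: Marshall propargylation, in which zerovalent palladium displaces the mesylate anti (SN2′), Et2Zn transmetalates to allenylzinc 9, and 9 adds to 2 through a cyclic SE2′ transition state; the propargylic centre (C3 of the target) thus forms with net inversion of the mesylate centre, and the carbinol centre (C2) forms anti to it because the aryl group avoids the allenyl substituent.

Step 7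
Reactants: 10 (1S,2R)-2-[(benzyloxy)methyl]-1-[4-(benzyloxy)-3,5-dimethoxyphenyl]-4-[tri(propan-2-yl)silyl]but-3-yn-1-ol; 11 trichloroethylene
Product: 13 2-(benzyloxy)-5-{(1S,2R)-2-[(benzyloxy)methyl]-1-[(E)-1,2-dichloroethenoxy]-4-[tri(propan-2-yl)silyl]but-3-yn-1-yl}-1,3-dimethoxybenzene, via dichloroacetylene 12 (not isolated)
Conditions: KH (2.2 equiv), THF, 0 °C → rt; then 11, −50 °C → rt
Reagents that add atoms: none
Why: first half of the alkoxide/trichloroethylene ynol ether synthesis, in which KH forms the alkoxide and dehydrochlorinates 11 to dichloroacetylene, to which the alkoxide adds trans to give the E dichlorovinyl ether; the bulky silyl cap and the benzyl ether should be inert to the alkoxide.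

Step 8
Reactants: 13 the (E)-1,2-dichlorovinyl ether of 10
Product: 16 3-({(1S,2R)-2-[(benzyloxy)methyl]-1-[4-(benzyloxy)-3,5-dimethoxyphenyl]-4-[tri(propan-2-yl)silyl]but-3-yn-1-yl}oxy)prop-2-yn-1-ol, via chloroalkynyl ether 14 (not isolated), via lithium alkynyl ether 15 (not isolated)
Conditions: n-BuLi (2.4 equiv), THF, −78 → −40 °C; then (CH2O)n, −40 → 0 °C
Reagents that add atoms: formaldehyde (as paraformaldehyde), C=O
Why: second half of the ynol ether synthesis, in which n-BuLi eliminates HCl to the chloroalkyne and exchanges Cl for Li, and the lithium alkynyl ether adds to formaldehyde (acetylide 1,2-addition) to place the one-carbon oxygenated placeholder on the future C7 while the silyl-capped alkyne stays untouched.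

Step 9
Reactants: 16 the silyl-capped hydroxymethyl ynol ether
Product: 17 3-({(1S,2R)-2-[(benzyloxy)methyl]-1-[4-(benzyloxy)-3,5-dimethoxyphenyl]but-3-yn-1-yl}oxy)prop-2-yn-1-ol
Conditions: TBAF (1.1 equiv), THF, 0 °C
Reagents that add atoms: none
Why: fluoride-induced protodesilylation of the alkynylsilane frees the terminal alkyne; the ynol ether is base-stable and is kept cold because benzylic alkynyl ethers rearrange on warming.

Step 10
Reactants: 17 the diyne alcohol
Product: 18 tert-butyl{[3-({(1S,2R)-2-[(benzyloxy)methyl]-1-[4-(benzyloxy)-3,5-dimethoxyphenyl]but-3-yn-1-yl}oxy)prop-2-yn-1-yl]oxy}dimethylsilane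
Conditions: TBSCl, imidazole (3 equiv), CH2Cl2, 0 °C
Reagents that add atoms: tert-butyldimethylsilyl chloride, CC(C)(C)[Si](C)(C)Cl
Why: silyl ether formation at the primary alcohol gives a bulky, non-coordinating CH2OTBS group on the ynol ether terminus, which is the steric control element of the next step.

Step 11
Reactants: 19 pent-4-yn-1-ol
Product: 20 tert-butyldimethyl(pent-4-yn-1-yloxy)silane
Conditions: TBSCl, imidazole, CH2Cl2, rt
Reagents that add atoms: tert-butyldimethylsilyl chloride, CC(C)(C)[Si](C)(C)Cl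
Why: silyl ether formation keeps a free hydroxyl away from the acid-sensitive ynol ether and the catalyst.

Step 12
Reactants: 18 the ynol ether–alkyne diyne; 20 tert-butyldimethyl(pent-4-yn-1-yloxy)silane
Product: 21 (2S,3R)-3-[(benzyloxy)methyl]-2-[4-(benzyloxy)-3,5-dimethoxyphenyl]-7-{[(tert-butyldimethylsilyl)oxy]methyl}-5-{3-[(tert-butyldimethylsilyl)oxy]propyl}-2,3-dihydro-1-benzofuran
Conditions: RhCl(PPh3)3 (5 mol %), 20 (4 equiv), toluene, 25–40 °C, slow addition of 18
Reagents that add atoms: none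
Why: Oxidative coupling of the ynol ether and the terminal alkyne of 18 on monovalent rhodium forms C3a–C7a and gives a bicyclic rhodacyclopentadiene of trivalent rhodium, into which 20 inserts before reductive elimination forms C4–C5 and C6–C7. The closest known reaction type is the RhCl(PPh3)3-catalysed crossed (2+2+2) cyclotrimerisation of heteroatom-linked 1,6-diynes (ynamide- and aryl alkynyl ether-linked) with terminal alkynes. The dihydrofuran ring closes by tether-directed coupling of C7a with C3a across the O1–C2–C3 link inside the five-membered metallacycle, and ring A closes when the C5–C6 unit of 20 bridges C4 and C7 of that metallacycle. No stereocentre is made, and C2 and C3 are spectators whose bonds are not touched under these neutral conditions. The step needs regioselective insertion of 20, which the CH2OTBS group on the rhodium-bound C7 should secure: the substituted carbon of 20 bonds to the unhindered C4–H end and its CH terminus to C7, which puts the side chain at C5. Cross- over self-trimerisation is favoured by slow addition of 18 to excess 20, and the temperature is held at or below 40 °C because benzylic alkynyl ethers undergo sigmatropic rearrangement on heating.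

Step 13
Reactants: 21 the bis-silyl ether from the cyclotrimerisation
Product: 22 3-{(2S,3R)-3-[(benzyloxy)methyl]-2-[4-(benzyloxy)-3,5-dimethoxyphenyl]-7-(hydroxymethyl)-2,3-dihydro-1-benzofuran-5-yl}propan-1-ol
Conditions: TBAF (2.5 equiv), THF, rt
Reagents that add atoms: none
Why: fluoride cleavage of both silyl ethers leaves the benzyl ethers intact and reveals the benzylic alcohol at C7.

Step 14
Reactants: 22 the diol
Product: 23 (2S,3R)-3-[(benzyloxy)methyl]-2-[4-(benzyloxy)-3,5-dimethoxyphenyl]-5-(3-hydroxypropyl)-2,3-dihydro-1-benzofuran-7-carbaldehyde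
Conditions: MnO2 (excess), CH2Cl2, rt
Reagents that add atoms: none
Why: MnO2 oxidises benzylic alcohols selectively, so only the C7 hydroxymethyl group should become the aldehyde while the aliphatic primary alcohol stays.

Step 15
Reactants: 23 the C7 aldehyde
Product: 25 (2S,3R)-3-[(benzyloxy)methyl]-2-[4-(benzyloxy)-3,5-dimethoxyphenyl]-5-(3-hydroxypropyl)-2,3-dihydro-1-benzofuran-7-ol, via aryl formate 24 (not isolated)
Conditions: m-CPBA (1.3 equiv), NaHCO3, CH2Cl2, 0 °C; then K2CO3, MeOH, rt
Reagents that add atoms: 3-chloroperoxybenzoic acid, OOC(=O)c1cccc(Cl)c1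
Why: Dakin-type Baeyer–Villiger oxidation, in which the electron-rich aryl group ortho to O1 migrates in the Criegee intermediate to give the aryl formate, whose methanolysis gives the C7 phenol.

Step 16
Reactants: 25 the C7 phenol
Product: 26 3-{(2S,3R)-3-[(benzyloxy)methyl]-2-[4-(benzyloxy)-3,5-dimethoxyphenyl]-7-methoxy-2,3-dihydro-1-benzofuran-5-yl}propan-1-ol
Conditions: MeI, K2CO3, acetone, 40 °C
Reagents that add atoms: iodomethane, CI
Why: Williamson methylation under carbonate conditions is selective for the phenoxide over the aliphatic alcohol.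

Step 17
Reactants: 26 the bis-benzyl ether
Product: 27 4-[(2S,3R)-3-(hydroxymethyl)-5-(3-hydroxypropyl)-7-methoxy-2,3-dihydro-1-benzofuran-2-yl]-2,6-dimethoxyphenol
Conditions: H2 (1 atm), Pd/C, EtOAc–MeOH, rt
Reagents that add atoms: none
Why: hydrogenolysis on palladium should cleave the phenolic and the primary benzyl ethers faster than the hindered cyclic benzylic C2–O1 bond, and the neutral conditions keep both stereocentres.

**Compound list**
1 | syringaldehyde | COc1cc(C=O)cc(OC)c1O | starting material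
2 | 4-(benzyloxy)-3,5-dimethoxybenzaldehyde | COc1cc(C=O)cc(OC)c1OCc1ccccc1 | intermediate
3 | (benzyloxy)acetaldehyde | O=CCOCc1ccccc1 | starting material
4 | ethynyltri(propan-2-yl)silane | C#C[Si](C(C)C)(C(C)C)C(C)C | starting material
5 | rac-1-(benzyloxy)-4-[tri(propan-2-yl)silyl]but-3-yn-2-ol | CC(C)[Si](C#CC(O)COCc1ccccc1)(C(C)C)C(C)C | intermediate
6 | 1-(benzyloxy)-4-[tri(propan-2-yl)silyl]but-3-yn-2-one | CC(C)[Si](C#CC(=O)COCc1ccccc1)(C(C)C)C(C)C | intermediate
7 | (2S)-1-(benzyloxy)-4-[tri(propan-2-yl)silyl]but-3-yn-2-ol | CC(C)[Si](C#C[C@H](O)COCc1ccccc1)(C(C)C)C(C)C | intermediate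
8 | (2S)-1-(benzyloxy)-4-[tri(propan-2-yl)silyl]but-3-yn-2-yl methanesulfonate | CC(C)[Si](C#C[C@H](OS(C)(=O)=O)COCc1ccccc1)(C(C)C)C(C)C | intermediate
9 | ethyl{(P)-4-(benzyloxy)-1-[tri(propan-2-yl)silyl]buta-1,2-dien-1-yl}zinc (zinc anti to the departed mesylate oxygen) | CC[Zn]C([Si](C(C)C)(C(C)C)C(C)C)=[C@@]=C([H])COCc1ccccc1 | intermediate
10 | (1S,2R)-2-[(benzyloxy)methyl]-1-[4-(benzyloxy)-3,5-dimethoxyphenyl]-4-[tri(propan-2-yl)silyl]but-3-yn-1-ol | COc1cc([C@@H](O)[C@@H](COCc2ccccc2)C#C[Si](C(C)C)(C(C)C)C(C)C)cc(OC)c1OCc1ccccc1 | intermediate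
11 | trichloroethylene | ClC=C(Cl)Cl | starting material
12 | dichloroacetylene | ClC#CCl | intermediate
13 | 2-(benzyloxy)-5-{(1S,2R)-2-[(benzyloxy)methyl]-1-[(E)-1,2-dichloroethenoxy]-4-[tri(propan-2-yl)silyl]but-3-yn-1-yl}-1,3-dimethoxybenzene | COc1cc([C@@H](O/C(Cl)=C\Cl)[C@@H](COCc2ccccc2)C#C[Si](C(C)C)(C(C)C)C(C)C)cc(OC)c1OCc1ccccc1 | intermediate
14 | chloroethynyl ether of 10 (1S,2R) | COc1cc([C@@H](OC#CCl)[C@@H](COCc2ccccc2)C#C[Si](C(C)C)(C(C)C)C(C)C)cc(OC)c1OCc1ccccc1 | intermediate
15 | lithioethynyl ether of 10 (1S,2R) | COc1cc([C@@H](OC#C[Li])[C@@H](COCc2ccccc2)C#C[Si](C(C)C)(C(C)C)C(C)C)cc(OC)c1OCc1ccccc1 | intermediate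
16 | 3-({(1S,2R)-2-[(benzyloxy)methyl]-1-[4-(benzyloxy)-3,5-dimethoxyphenyl]-4-[tri(propan-2-yl)silyl]but-3-yn-1-yl}oxy)prop-2-yn-1-ol | COc1cc([C@@H](OC#CCO)[C@@H](COCc2ccccc2)C#C[Si](C(C)C)(C(C)C)C(C)C)cc(OC)c1OCc1ccccc1 | intermediate
17 | 3-({(1S,2R)-2-[(benzyloxy)methyl]-1-[4-(benzyloxy)-3,5-dimethoxyphenyl]but-3-yn-1-yl}oxy)prop-2-yn-1-ol | COc1cc([C@@H](OC#CCO)[C@@H](COCc2ccccc2)C#C)cc(OC)c1OCc1ccccc1 | intermediate
18 | tert-butyl{[3-({(1S,2R)-2-[(benzyloxy)methyl]-1-[4-(benzyloxy)-3,5-dimethoxyphenyl]but-3-yn-1-yl}oxy)prop-2-yn-1-yl]oxy}dimethylsilane | COc1cc([C@@H](OC#CCO[Si](C)(C)C(C)(C)C)[C@@H](COCc2ccccc2)C#C)cc(OC)c1OCc1ccccc1 | intermediate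
19 | pent-4-yn-1-ol | C#CCCCO | starting material
20 | tert-butyldimethyl(pent-4-yn-1-yloxy)silane | C#CCCCO[Si](C)(C)C(C)(C)C | intermediate
21 | (2S,3R)-3-[(benzyloxy)methyl]-2-[4-(benzyloxy)-3,5-dimethoxyphenyl]-7-{[(tert-butyldimethylsilyl)oxy]methyl}-5-{3-[(tert-butyldimethylsilyl)oxy]propyl}-2,3-dihydro-1-benzofuran | COc1cc([C@H]2Oc3c(CO[Si](C)(C)C(C)(C)C)cc(CCCO[Si](C)(C)C(C)(C)C)cc3[C@@H]2COCc2ccccc2)cc(OC)c1OCc1ccccc1 | intermediate
22 | 3-{(2S,3R)-3-[(benzyloxy)methyl]-2-[4-(benzyloxy)-3,5-dimethoxyphenyl]-7-(hydroxymethyl)-2,3-dihydro-1-benzofuran-5-yl}propan-1-ol | COc1cc([C@H]2Oc3c(CO)cc(CCCO)cc3[C@@H]2COCc2ccccc2)cc(OC)c1OCc1ccccc1 | intermediate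
23 | (2S,3R)-3-[(benzyloxy)methyl]-2-[4-(benzyloxy)-3,5-dimethoxyphenyl]-5-(3-hydroxypropyl)-2,3-dihydro-1-benzofuran-7-carbaldehyde | COc1cc([C@H]2Oc3c(C=O)cc(CCCO)cc3[C@@H]2COCc2ccccc2)cc(OC)c1OCc1ccccc1 | intermediate
24 | (2S,3R)-3-[(benzyloxy)methyl]-2-[4-(benzyloxy)-3,5-dimethoxyphenyl]-5-(3-hydroxypropyl)-2,3-dihydro-1-benzofuran-7-yl formate | COc1cc([C@H]2Oc3c(OC=O)cc(CCCO)cc3[C@@H]2COCc2ccccc2)cc(OC)c1OCc1ccccc1 | intermediate
25 | (2S,3R)-3-[(benzyloxy)methyl]-2-[4-(benzyloxy)-3,5-dimethoxyphenyl]-5-(3-hydroxypropyl)-2,3-dihydro-1-benzofuran-7-ol | COc1cc([C@H]2Oc3c(O)cc(CCCO)cc3[C@@H]2COCc2ccccc2)cc(OC)c1OCc1ccccc1 | intermediate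
26 | 3-{(2S,3R)-3-[(benzyloxy)methyl]-2-[4-(benzyloxy)-3,5-dimethoxyphenyl]-7-methoxy-2,3-dihydro-1-benzofuran-5-yl}propan-1-ol | COc1cc([C@H]2Oc3c(OC)cc(CCCO)cc3[C@@H]2COCc2ccccc2)cc(OC)c1OCc1ccccc1 | intermediate
27 | 4-[(2S,3R)-3-(hydroxymethyl)-5-(3-hydroxypropyl)-7-methoxy-2,3-dihydro-1-benzofuran-2-yl]-2,6-dimethoxyphenol | COc1cc([C@H]2Oc3c(OC)cc(CCCO)cc3[C@@H]2CO)cc(OC)c1O | target

**Step count**
Total: 17 steps. Longest linear sequence: 15 steps (3 → 5 → 6 → 7 → 8 → 10 → 13 → 16 → 17 → 18 → 21 → 22 → 23 → 25 → 26 → 27; steps 1 and 11 are side branches).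

**Steps most likely to fail**

1. Step 12. Alkyne 20 may insert in both orientations, which would put the side chain at C6. The benzylic alkynyl ether may rearrange or hydrate before the metal captures it, and 20 may self-trimerise. Fallback: a temporary silicon tether delivers the third alkyne intramolecularly; it sets out from 18 and 19 and comes back at 22. Alcohol 19 is monosilylated with excess iPr2SiCl2 (Et3N, CH2Cl2) to chlorodi(propan-2-yl)(pent-4-yn-1-yloxy)silane F1. The lithium acetylide of 18 (n-BuLi, THF, −78 °C; the ynol ether terminus is blocked) is silylated with it to give the silicon-tethered triyne F2. RhCl(PPh3)3 in toluene at 25–40 °C should close all rings to the benzo-fused oxasilepine F3, in which the seven-membered Si–O ring can only form with the chain carbon bonded to C4. TBAF in wet DMF at 70 °C then protodesilylates C4 and cleaves the Si–O and TBS ether bonds to give 22.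

2. Step 6. Facial selectivity toward the aromatic aldehyde may be poor, so the carbinol epimer forms alongside 10, and some allenyl reagent may be lost by elimination. Fallback: the carbinol centre is reset by reagent-controlled reduction; it sets out from the step 6 product mixture and comes back at 10. The mixture of 10 and its (1R,2R) epimer F4, which share the C2 configuration, is oxidised (Dess–Martin periodinane, NaHCO3, CH2Cl2) to the aryl ketone F5. Corey–Bakshi–Shibata reduction ((R)-Me-CBS oxazaborolidine, BH3·SMe2, THF, −30 °C) should then return 10.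

3. Step 7. The hindered secondary benzylic alkoxide may capture dichloroacetylene slowly and degrade on standing with KH. Fallback: the ynol ether carbons are brought in through a formate instead; it sets out from 10 and comes back at 15, which goes on as in step 8. Alcohol 10 is formylated (formic acetic anhydride, pyridine) to the formate F6. Dibromomethylenation of the formate carbonyl (PPh3, CBr4, CH2Cl2; Ramirez-type olefination) gives the 1,1-dibromovinyl ether F7. n-BuLi (2.2 equiv, THF, −78 °C) converts F7 by elimination and Br/Li exchange into lithium alkynyl ether 15.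

**Further compounds**
F1 | step 12 | chlorodi(propan-2-yl)(pent-4-yn-1-yloxy)silane | CC(C)[Si](Cl)(OCCCC#C)C(C)C
F2 | step 12 | silicon-tethered triyne: 18 with its terminal alkyne carbon bearing Si(i-Pr)2–O–(CH2)3–C≡CH | COc1cc([C@@H](OC#CCO[Si](C)(C)C(C)(C)C)[C@@H](COCc2ccccc2)C#C[Si](C(C)C)(C(C)C)OCCCC#C)cc(OC)c1OCc1ccccc1
F3 | step 12 | benzo-fused oxasilepine: (2S,3R)-dihydrobenzofuran with C4–Si(i-Pr)2–O–(CH2)3–C5 ring and C7 CH2OTBS | COc1cc([C@H]2Oc3c(CO[Si](C)(C)C(C)(C)C)cc4CCCO[Si](C(C)C)(C(C)C)c4c3[C@@H]2COCc2ccccc2)cc(OC)c1OCc1ccccc1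
F4 | step 6 | (1R,2R)-2-[(benzyloxy)methyl]-1-[4-(benzyloxy)-3,5-dimethoxyphenyl]-4-[tri(propan-2-yl)silyl]but-3-yn-1-ol | COc1cc([C@H](O)[C@@H](COCc2ccccc2)C#C[Si](C(C)C)(C(C)C)C(C)C)cc(OC)c1OCc1ccccc1
F5 | step 6 | (2R)-2-[(benzyloxy)methyl]-1-[4-(benzyloxy)-3,5-dimethoxyphenyl]-4-[tri(propan-2-yl)silyl]but-3-yn-1-one | COc1cc(C(=O)[C@@H](COCc2ccccc2)C#C[Si](C(C)C)(C(C)C)C(C)C)cc(OC)c1OCc1ccccc1
F6 | step 7 | (1S,2R)-2-[(benzyloxy)methyl]-1-[4-(benzyloxy)-3,5-dimethoxyphenyl]-4-[tri(propan-2-yl)silyl]but-3-yn-1-yl formate | COc1cc([C@@H](OC=O)[C@@H](COCc2ccccc2)C#C[Si](C(C)C)(C(C)C)C(C)C)cc(OC)c1OCc1ccccc1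
F7 | step 7 | 2,2-dibromoethenyl ether of 10 (1S,2R) | COc1cc([C@@H](OC=C(Br)Br)[C@@H](COCc2ccccc2)C#C[Si](C(C)C)(C(C)C)C(C)C)cc(OC)c1OCc1ccccc1
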